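**Plan**

- Target as read: ring A is a (5R)-oxolan-2-one with a 5-(2-methylprop-1-enyl) group and a 3Z-alkylidene chain (chain cis to C2=O); ring B is a furan-2(5H)-one substituted at C4; the chain between them (C1–C11, counted from the alkylidene carbon) is a 4E,8E,10E-triene.
- Retrosynthetic cuts, in order: ring B at O1–C5 together with C4–C11 of the chain (one palladium event, dienyl iodide + buta-2,3-dienoic acid); C10=C11 (Takai iodo-olefination of an enal); the exocyclic C3=C1 alkene of ring A (Horner–Wadsworth–Emmons); C10–C11 of farnesyl acetate (oxidative cleavage); the C3–P bond and the carbinol C–H of ring A.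
- Enabling feature: in ring B, C3=C4–C5 is an allyl unit whose central C4 bears the dienyl chain and whose terminal C5 is an unsubstituted CH2 bound to the ring oxygen of the C2 carboxyl. This is the retron of a 2,3-allenoic acid that takes an alkenyl group at the central allene carbon and its own carboxylate oxygen at the terminal one.
- Forward order: the C12 chain from (2E,6E)-farnesyl acetate (steps 1–3); ring A (steps 4–6); union by olefination (step 7); chain end advanced to the dienyl iodide (steps 8–9); ring B closed last (step 10).
- Stereochemistry: C5 (R) of ring A from a Corey–Bakshi–Shibata reduction with the (S)-catalyst; 4E and 8E from farnesyl acetate; 3Z from the kinetically controlled olefination; 10E from the Takai reaction, retained in the palladium step.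

Key step: step 10

Assumption: buta-2,3-dienoic acid is taken as purchasable; it is otherwise accessible by saponification of commercial ethyl buta-2,3-dienoate.

**Route**

Step 1
Reactants: 1 (2E,6E)-farnesyl acetate
Product: 2 (2E,6E)-10-bromo-11-hydroxy-3,7,11-trimethyldodeca-2,6-dien-1-yl acetate (racemic at C10)
Conditions: NBS (1.1 equiv), THF/H2O, 0 °C
Reagents that add atoms: N-bromosuccinimide (O=C1CCC(=O)N1Br); water (O)
Why: Electrophilic bromohydrin formation in aqueous medium should occur preferentially at the terminal, most exposed trisubstituted alkene of the folded polyene, with water opening the bromonium ion at the tertiary carbon; the new stereocenter is racemic and is destroyed in step 3.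

Step 2
Reactants: 2 bromohydrin acetate
Product: 3 (2E,6E)-10,11-epoxy-3,7,11-trimethyldodeca-2,6-dien-1-ol (racemic epoxide)
Conditions: K2CO3 (3 equiv), MeOH, rt
Reagents that add atoms: none
Why: Intramolecular Williamson closure of the bromohydrin gives the epoxide while base-catalysed methanolysis removes the acetate, freeing the allylic alcohol that is oxidised in step 8.

Step 3
Reactants: 3 epoxy alcohol
Product: 5 (4E,8E)-10-hydroxy-4,8-dimethyldeca-4,8-dienal, via triol 4 (not isolated)
Conditions: H5IO6 (1.2 equiv), THF/H2O, 0 °C
Reagents that add atoms: water (O)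
Why: Aqueous periodic acid hydrolyses the trisubstituted epoxide to triol 4 (water enters at the tertiary carbon, and that oxygen later leaves with the acetone) and cleaves the vicinal diol in the same flask (Malaprade glycol cleavage); the allylic alcohol and both E alkenes should be untouched.

Step 4
Reactants: 6 methyl 4-chloro-4-oxobutanoate; 7 (2-methylprop-1-enyl)magnesium bromide
Product: 8 methyl 6-methyl-4-oxohept-5-enoate
Conditions: CuI (5 mol%), THF, −78 °C → −40 °C
Reagents that add atoms: none
Why: Copper-catalysed acylation of a Grignard reagent by an acid chloride at low temperature stops at the ketone and spares the much less electrophilic methyl ester.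

Step 5
Reactants: 8 enone ester
Product: 10 (5R)-5-(2-methylprop-1-enyl)oxolan-2-one, via hydroxy ester 9 (not isolated)
Conditions: (S)-2-methyl-CBS-oxazaborolidine (15 mol%), catecholborane (1.5 equiv), toluene, −78 °C; MeOH quench, aqueous work-up; then PPTS (cat.), CH2Cl2, rt
Reagents that add atoms: none
Why: Corey–Bakshi–Shibata reduction: the (S)-oxazaborolidine binds the enone with the isobutenyl group as the large substituent and delivers hydride 1,2 to give the R carbinol, which closes ring A by mild acid-catalysed transesterification without touching the stereocenter.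

Step 6
Reactants: 10 lactone
Product: 12 diethyl [(5R)-5-(2-methylprop-1-enyl)-2-oxooxolan-3-yl]phosphonate (mixture at C3), via lactonyl phosphonite 11 (not isolated)
Conditions: LiN(iPr)2 (1.1 equiv), THF, −78 °C; ClP(OEt)2, −78 °C → rt; then 30% H2O2, 0 °C
Reagents that add atoms: diethyl chlorophosphite (CCOP(Cl)OCC); hydrogen peroxide (OO)
Why: The kinetic lithium enolate of the lactone is phosphinylated on carbon by the soft trivalent phosphorus chloride and the phosphonite is oxidised to the phosphonate (enolate C-phosphonylation); the new C3 center is of no consequence because it becomes sp2 in step 7.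

Step 7
Reactants: 12 phosphono lactone; 5 hydroxy aldehyde
Product: 13 (3Z,5R)-3-[(4E,8E)-10-hydroxy-4,8-dimethyldeca-4,8-dien-1-ylidene]-5-(2-methylprop-1-enyl)oxolan-2-one
Conditions: KN(SiMe3)2 (1.05 equiv), 18-crown-6 (3 equiv), THF, −78 °C; then 5, −78 °C → −40 °C
Reagents that add atoms: none
Why: Horner–Wadsworth–Emmons olefination of an α-phosphono lactone with the potassium ion sequestered by the crown ether at low temperature is under kinetic control and should favour the Z-alkylidene lactone (chain cis to the carbonyl), the minor E isomer being removed by chromatography; the free primary alcohol is too weakly acidic to quench the phosphonate anion.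

Step 8
Reactants: 13 allylic alcohol
Product: 14 (2E,6E,10Z)-3,7-dimethyl-10-[(5R)-5-(2-methylprop-1-enyl)-2-oxooxolan-3-ylidene]deca-2,6-dienal
Conditions: TEMPO (10 mol%), PhI(OAc)2 (1.1 equiv), CH2Cl2, rt
Reagents that add atoms: none
Why: Oxoammonium-catalysed oxidation converts the primary allylic alcohol to the enal without E/Z isomerisation of the adjacent alkene and without touching the other alkenes or the lactone.

Step 9
Reactants: 14 enal
Product: 15 (3Z,5R)-3-[(4E,8E,10E)-11-iodo-4,8-dimethylundeca-4,8,10-trien-1-ylidene]-5-(2-methylprop-1-enyl)oxolan-2-one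
Conditions: CrCl2 (6 equiv), CHI3 (2 equiv), THF/1,4-dioxane, 0 °C → rt, dark
Reagents that add atoms: iodoform (IC(I)I)
Why: Takai olefination: the geminal dichromium species from iodoform adds to the aldehyde and eliminates to the E-iodoalkene, here an (E,E)-dienyl iodide; the lactone and its conjugated alkene are inert to divalent chromium.

Step 10
Reactants: 15 dienyl iodide; 16 buta-2,3-dienoic acid (1.5 equiv)
Product: 17 (3Z,5R)-3-[(4E,8E,10E)-4,8-dimethyl-11-(5-oxo-2,5-dihydrofuran-3-yl)undeca-4,8,10-trien-1-ylidene]-5-(2-methylprop-1-enyl)oxolan-2-one (target)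
Conditions: Pd(PPh3)4 (5 mol%), Ag2CO3 (10 mol%), K2CO3 (2 equiv), MeCN, 60 °C, dark
Reagents that add atoms: none
Why: Zerovalent palladium inserts into the C–I bond of 15 with retention, Ag+ removes iodide, and the cationic dienylpalladium adds across the allene of the carboxylate of 16 with the dienyl group going to the central carbon (future C4 of ring B), which gives an η3-allylpalladium over C3–C4–C5; the tethered carboxylate oxygen then attacks the unsubstituted CH2 terminus (C5), forming the O1–C5 bond and returning zerovalent palladium. The closest known reaction type is the palladium/silver-cocatalysed coupling–cyclisation of 2,3-allenoic acids with aryl and alkenyl halides to 4-substituted butenolides. Ring B closes as a five-membered ring by intramolecular allylic substitution in which all three allyl carbons become ring members (formally 5-endo at the allene terminus, made feasible by the η3-allyl metal electrophile; only the allyl isomer with the carboxylate anti can close, and η3–η1–η3 exchange supplies it). No stereocenter is formed, and the E,E geometry of the diene is carried over from 15 because oxidative addition and insertion are stereoretentive. The step needs regioselectivity (C–C bond at the central allene carbon, C–O bond at CH2 and not at the carboxyl-bearing CH, which would give a three-membered lactone) and chemoselectivity for the C(sp2)–I bond over the allylic C5–O bond of ring A, secured by the much faster oxidative addition of the alkenyl iodide and the poor coordination of the trisubstituted isobutenyl alkene. The mild carbonate base should leave the Z-alkylidene lactone and the acidic C5 methylene of the product untouched.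

**Compound list**

1 | (2E,6E)-farnesyl acetate | CC(C)=CCC/C(C)=C/CC/C(C)=C/COC(C)=O | starting material
2 | (2E,6E)-10-bromo-11-hydroxy-3,7,11-trimethyldodeca-2,6-dien-1-yl acetate (racemic at C10) | CC(C)(O)C(Br)CC/C(C)=C/CC/C(C)=C/COC(C)=O | intermediate
3 | (2E,6E)-10,11-epoxy-3,7,11-trimethyldodeca-2,6-dien-1-ol (racemic) | CC1(C)OC1CC/C(C)=C/CC/C(C)=C/CO | intermediate
4 | (2E,6E)-3,7,11-trimethyldodeca-2,6-diene-1,10,11-triol (racemic at C10) | CC(C)(O)C(O)CC/C(C)=C/CC/C(C)=C/CO | intermediate
5 | (4E,8E)-10-hydroxy-4,8-dimethyldeca-4,8-dienal | O=CCC/C(C)=C/CC/C(C)=C/CO | intermediate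
6 | methyl 4-chloro-4-oxobutanoate | COC(=O)CCC(Cl)=O | starting material
7 | (2-methylprop-1-enyl)magnesium bromide | CC(C)=C[Mg]Br | starting material
8 | methyl 6-methyl-4-oxohept-5-enoate | COC(=O)CCC(=O)C=C(C)C | intermediate
9 | methyl (4R)-4-hydroxy-6-methylhept-5-enoate | COC(=O)CC[C@@H](O)C=C(C)C | intermediate
10 | (5R)-5-(2-methylprop-1-enyl)oxolan-2-one | CC(C)=C[C@H]1CCC(=O)O1 | intermediate
11 | diethyl [(5R)-5-(2-methylprop-1-enyl)-2-oxooxolan-3-yl]phosphonite | CC(C)=C[C@H]1CC(P(OCC)OCC)C(=O)O1 | intermediate
12 | diethyl [(5R)-5-(2-methylprop-1-enyl)-2-oxooxolan-3-yl]phosphonate (mixture at C3) | CC(C)=C[C@H]1CC(P(=O)(OCC)OCC)C(=O)O1 | intermediate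
13 | (3Z,5R)-3-[(4E,8E)-10-hydroxy-4,8-dimethyldeca-4,8-dien-1-ylidene]-5-(2-methylprop-1-enyl)oxolan-2-one | CC(C)=C[C@H]1C/C(=C/CC/C(C)=C/CC/C(C)=C/CO)C(=O)O1 | intermediate
14 | (2E,6E,10Z)-3,7-dimethyl-10-[(5R)-5-(2-methylprop-1-enyl)-2-oxooxolan-3-ylidene]deca-2,6-dienal | CC(C)=C[C@H]1C/C(=C/CC/C(C)=C/CC/C(C)=C/C=O)C(=O)O1 | intermediate
15 | (3Z,5R)-3-[(4E,8E,10E)-11-iodo-4,8-dimethylundeca-4,8,10-trien-1-ylidene]-5-(2-methylprop-1-enyl)oxolan-2-one | CC(C)=C[C@H]1C/C(=C/CC/C(C)=C/CC/C(C)=C/C=C/I)C(=O)O1 | intermediate
16 | buta-2,3-dienoic acid | C=C=CC(=O)O | starting material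
17 | (3Z,5R)-3-[(4E,8E,10E)-4,8-dimethyl-11-(5-oxo-2,5-dihydrofuran-3-yl)undeca-4,8,10-trien-1-ylidene]-5-(2-methylprop-1-enyl)oxolan-2-one | CC(C)=C[C@H]1C/C(=C/CC/C(C)=C/CC/C(C)=C/C=C/C2=CC(=O)OC2)C(=O)O1 | target

**Totals and risks**

Total step count: 10. Longest linear sequence: 7 steps (steps 1–3 and 7–10, or steps 4–10).

Steps most likely to fail:

1. Step 7. Kinetic control may be lost through equilibration of the adducts, which would give mainly the thermodynamically preferred E-alkylidene lactone, or the diethyl phosphonate anion may add too slowly at low temperature. The fallback sets out from 10 and 5 and comes back at 13. Aldehyde 5 is silylated (TBSCl, imidazole, DMF) to (4E,8E)-10-[(tert-butyldimethylsilyl)oxy]-4,8-dimethyldeca-4,8-dienal F1. The lithium enolate of 10 (LiN(iPr)2, THF, −78 °C), a ring-locked E(O)-enolate, should add to F1 through a closed transition state to give mainly the anti aldol (5R)-3-[(4E,8E)-10-[(tert-butyldimethylsilyl)oxy]-1-hydroxy-4,8-dimethyldeca-4,8-dienyl]-5-(2-methylprop-1-enyl)oxolan-2-one F2. Anti-periplanar dehydration of the anti aldol under Mitsunobu-type activation (PPh3, diethyl azodicarboxylate, THF) places the chain cis to the carbonyl and gives the silyl ether of 13 F3. HF·pyridine in THF then frees 13.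

2. Step 10. Zerovalent palladium may ionise the allylic C5–O bond of ring A (ring opening or racemisation), the carbonate may degrade the butenolide at its acidic methylene, or silver may cycloisomerise or oligomerise 16 before coupling. The fallback sets out from 15 and comes back at 17. It is a palladium-free and base-free copper-mediated Stille-type coupling of 15 with 4-(tributylstannyl)furan-2(5H)-one F4, using copper thiophene-2-carboxylate Cu(O2CC4H3S) (1.5 equiv) in NMP at 0 °C → rt. F4 is made from purchasable 4-bromofuran-2(5H)-one and Sn2Bu6 with Pd(PPh3)4 (cat.) in toluene at 80 °C. Ring B is then brought in preformed and only the C4–C11 bond is made.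

3. Step 9. The iodo-olefination may give incomplete E selectivity, and the dienyl iodide may isomerise or decompose under light or traces of acid during isolation. The fallback sets out from 14 and comes back at 17, bypassing 15. It is an E-selective Horner–Wadsworth–Emmons olefination of 14 with the anion of diethyl [(5-oxo-2,5-dihydrofuran-3-yl)methyl]phosphonate F5 (LiN(SiMe3)2, THF, −78 °C → 0 °C), which forms the C10=C11 alkene with ring B already in place. F5 is made by an Arbuzov reaction of purchasable 4-(bromomethyl)furan-2(5H)-one with P(OEt)3.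

**Further compounds**

F1 | step 7 | (4E,8E)-10-[(tert-butyldimethylsilyl)oxy]-4,8-dimethyldeca-4,8-dienal | O=CCC/C(C)=C/CC/C(C)=C/CO[Si](C)(C)C(C)(C)C
F2 | step 7 | (5R)-3-[(4E,8E)-10-[(tert-butyldimethylsilyl)oxy]-1-hydroxy-4,8-dimethyldeca-4,8-dienyl]-5-(2-methylprop-1-enyl)oxolan-2-one (anti at C3/C1′, mixture at C3) | CC(C)=C[C@H]1CC(C(O)CC/C(C)=C/CC/C(C)=C/CO[Si](C)(C)C(C)(C)C)C(=O)O1
F3 | step 7 | (3Z,5R)-3-[(4E,8E)-10-[(tert-butyldimethylsilyl)oxy]-4,8-dimethyldeca-4,8-dien-1-ylidene]-5-(2-methylprop-1-enyl)oxolan-2-one | CC(C)=C[C@H]1C/C(=C/CC/C(C)=C/CC/C(C)=C/CO[Si](C)(C)C(C)(C)C)C(=O)O1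
F4 | step 10 | 4-(tributylstannyl)furan-2(5H)-one | CCCC[Sn](CCCC)(CCCC)C1=CC(=O)OC1
F5 | step 9 | diethyl [(5-oxo-2,5-dihydrofuran-3-yl)methyl]phosphonate | CCOP(=O)(OCC)CC1=CC(=O)OC1
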